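**Plan**

Numbering (elemanolide): ring C5–C10; C10 carries vinyl (C1=C2, α) and CH2OH (C14, β); C5 carries C4(=C3H2)C15H2OH; lactone O–C6 / C7–C11(=C13H2)–C12; ester on C8–O; β is the face of C14.
Retrosynthesis: the C8 ester, the C15 hydroxyl and the lactone (cyclocarbonylation of a C6-hydroxy, C7-ethynyl unit) are removed first; C5–C6 and C7–C8 are then cut together. The enabling feature is that the C8 oxygen and the sp2 carbon C4 on C5 are 1,5-related across C6–C7, and C15 on C4 can reach C8. Ring C5–C10 is therefore the retro-aldol product of a bicyclo[2.2.2]octanone (bridgeheads C5 and C8, temporary bridge C4–C15), which a Diels–Alder reaction on the dimethoxycyclohexadiene ring C5–C4–C15–C8–C9–C10 provides.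
Forward: Birch alkylation builds C10 and the temporary diene ring. A boronic-ester tether from the future vinyl carbon C1 delivers an (E)-β-boryl acrylate across C5/C8, and acid then cleaves C8–C15 to release the cyclohexane. The C4 methylene, C8 hydroxyl, C7 alkyne, C8 ester, C6 hydroxyl, lactone and C15 hydroxyl follow.
Stereochemistry: the tether fixes C6 (boron α, later oxygen with retention), C5 and C10 relative to one another. C7 settles β by enolization, and C8 comes from hydride delivery by the C14 hydroxyl. Absolute configuration comes from separating the two (+)-pinanediol boronates of the racemic cycloadduct.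

Key step: step 4

Step 1
Reactants: 1 methyl 3,5-dimethoxybenzoate
Product: 3 methyl 3,5-dimethoxy-1-[(triisopropylsilyloxy)methyl]cyclohexa-2,5-diene-1-carboxylate, via lithium ester dienolate 2 (not isolated)
Conditions: Li, NH3(l), THF, t-BuOH (1 equiv), −78 °C; then i-Pr3SiOCH2Cl, −78 → −33 °C
Reagents that add atoms: (triisopropylsilyloxy)methyl chloride, ClCO[Si](C(C)C)(C(C)C)C(C)C
Why: Birch reductive alkylation: two-electron reduction of the benzoate gives the cross-conjugated ester dienolate 2, which the chloromethyl ether alkylates at the ipso carbon to create the quaternary (not yet stereogenic) C10 between two enantiotopic methyl enol ethers.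

Step 2
Reactants: 3 methyl 3,5-dimethoxy-1-[(triisopropylsilyloxy)methyl]cyclohexa-2,5-diene-1-carboxylate
Product: 4 {3,5-dimethoxy-1-[(triisopropylsilyloxy)methyl]cyclohexa-2,5-dien-1-yl}methanol
Conditions: LiAlH4, Et2O, 0 °C; basic work-up
Reagents that add atoms: none
Why: LiAlH4 reduction of the neopentyl ester gives the primary alcohol that will carry the tether (the future vinyl carbon C1), the enol ethers and the silyl ether being inert under the basic work-up.

Step 3
Reactants: 5 ethyl (E)-3-(4,4,5,5-tetramethyl-1,3,2-dioxaborolan-2-yl)prop-2-enoate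
Product: 6 [(E)-3-ethoxy-3-oxoprop-1-en-1-yl]boronic acid
Conditions: NaIO4, NH4OAc, acetone–H2O, rt
Reagents that add atoms: water, O
Why: Periodate glycol cleavage of the pinacol released in the hydrolytic equilibrium frees the boronic acid, whose B–OH groups can then exchange with an alcohol.

Step 4
Reactants: 4 {3,5-dimethoxy-1-[(triisopropylsilyloxy)methyl]cyclohexa-2,5-dien-1-yl}methanol; 6 [(E)-3-ethoxy-3-oxoprop-1-en-1-yl]boronic acid
Product: 10 bicyclo[2.2.2]octene alcohol (bridgeheads C5–H and C8–OMe; bridge C4(OMe)=C15H on the β face; 6α-[(+)-pinanediolatoboryl]; 7β-CO2Et; 10α-CH2OH; 10β-CH2OSi(i-Pr)3), via mixed boronic ester 7 (not isolated), via conjugated diene boronic ester 8 (not isolated), via cyclic boronic ester cycloadduct 9 (not isolated)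
Conditions: 6 (1.3 equiv), 4 Å molecular sieves, pyridinium p-toluenesulfonate (5 mol %), PhMe, 80 °C; then (+)-pinanediol, rt; chromatographic separation of the two diastereomers
Reagents that add atoms: (1S,2S,3R,5S)-pinane-2,3-diol, C[C@@]1([C@H]2C[C@H](C2(C)C)C[C@H]1O)O
Why: The CH2OH arm of 4 exchanges onto boron (7), acid moves one enol ether double bond into conjugation to give diene 8 (its mirror-image regioisomer forms equally and the two equilibrate through the symmetric 1,3-dimethoxycyclohexenyl cation), and the tethered (E)-β-boryl acrylate then adds across C5 and C8 in a type 1 intramolecular Diels–Alder reaction that forms C5–C6 and C7–C8 together. The closest known reaction types are the boron-tethered intramolecular Diels–Alder reaction of dienols with alkenylboronic acids and the acid-promoted in situ conjugation–cycloaddition of Birch 1,4-dienes. Two rings close, the six-membered 1,2-oxaborinane of the tether (C5–C10–C1–O–B–C6) and the cyclohexene C5–C6–C7–C8–C15=C4 of the bicyclo[2.2.2]octene, both in one suprafacial [4+2] addition on the diene face that carries the tethered arm. The tether places boron exo at C6 and cis to C1 on C10, which fixes C6, the bridgeheads C5 and C8 and the now stereogenic C10 relative to one another (C4 ends trans to boron and cis to C14), while the ester at C7 goes endo by the Alder rule and is in any case corrected later by enolization. The step needs C5-to-C6 regiochemistry and a single diene face: both methoxy groups make C5 the nucleophilic terminus, which matches the boron-bearing β-carbon of the acrylate, and the six-membered tether allows no other pairing or face. The cycloadduct is necessarily racemic, so boron is transferred to (+)-pinanediol and the two diastereomeric boronates should be separable by chromatography, 10 being the one with the configuration drawn; the pinanediol ester then protects boron until step 17.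

Step 5
Reactants: 10 bicyclo[2.2.2]octene alcohol
Product: 11 bicyclo[2.2.2]octene aldehyde (10α-CHO)
Conditions: Dess–Martin periodinane, pyridine, CH2Cl2, 0 °C → rt
Reagents that add atoms: none
Why: Dess–Martin oxidation of the neopentyl primary alcohol gives a non-enolizable aldehyde, pyridine buffering the acetic acid so that the enol ether survives.

Step 6
Reactants: 11 bicyclo[2.2.2]octene aldehyde
Product: 12 10α-vinyl bicyclo[2.2.2]octene
Conditions: Ph3PCH3Br, KN(SiMe3)2, THF, 0 °C; then 11, −78 → 0 °C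
Reagents that add atoms: methyltriphenylphosphonium bromide, [Br-].C[P+](c1ccccc1)(c1ccccc1)c1ccccc1
Why: Wittig methylenation installs the C10 vinyl group (C1=C2) at a stage where no ketone is unmasked and no stereocenter can epimerize.

Step 7
Reactants: 12 10α-vinyl bicyclo[2.2.2]octene
Product: 14 cyclohexanone (5β-acetyl; 6α-[(+)-pinanediolatoboryl]; 7β-CO2Et; 8-oxo; 10α-vinyl; 10β-CH2OSi(i-Pr)3), via bicyclic β-methoxy ketone 13 (not isolated)
Conditions: 2 M HCl (aq), THF, 0 °C → rt
Reagents that add atoms: water, O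
Why: Acid hydrolysis of the enol ether gives ketone 13, whose bridgehead methoxy group then drives a retro-aldol cleavage of C8–C15 (oxocarbenium at C8, enol at C4); this releases the strain of the bicycle and leaves ring C5–C10 with the 5β-acetyl group as set in step 4, the C8 ketone held as an enolizable β-keto ester and C7 free to take the equatorial β orientation.

Step 8
Reactants: 14 cyclohexanone
Product: 15 5β-isopropenyl β-keto ester
Conditions: Cp2Ti(μ-Cl)(μ-CH2)AlMe2, pyridine (cat.), THF–PhMe, −40 → 0 °C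
Reagents that add atoms: Tebbe reagent Cp2Ti(μ-Cl)(μ-CH2)AlMe2, C[Al-]1(C)C[Ti]([Cl+]1)(C1C=CC=C1)C1C=CC=C1
Why: Tebbe methylenation converts the methyl ketone into the isopropenyl group (new carbon C3) under non-basic conditions, so the enolizable C5 is not epimerized, while the β-keto ester is masked as its titanium enolate.

Step 9
Reactants: 15 5β-isopropenyl β-keto ester
Product: 16 C14 alcohol (10β-CH2OH β-keto ester)
Conditions: HF·pyridine, pyridine, THF, 0 °C → rt
Reagents that add atoms: none
Why: Fluoride cleavage of the triisopropylsilyl ether frees the C14 hydroxyl, the pinanediol boronate, the β-keto ester and the alkenes being inert.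

Step 10
Reactants: 16 C14 alcohol
Product: 17 diol (8α-OH; 7β-CO2Et; 10β-CH2OH)
Conditions: Me4NBH(OAc)3, AcOH–MeCN, −20 °C
Reagents that add atoms: none
Why: Hydroxyl-directed triacetoxyborohydride reduction (Evans–Saksena type): the axial C14–O–BH(OAc)2 group delivers hydride across the ring to the β face of the C8 carbonyl, so the new hydroxyl is 8α (equatorial) and the ester at C7 is fixed trans to it.

Step 11
Reactants: 17 diol
Product: 18 C14 tert-butyldimethylsilyl ether (8α-OH free)
Conditions: t-BuMe2SiCl, imidazole, DMF, 0 °C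
Reagents that add atoms: tert-butyldimethylsilyl chloride, CC(C)(C)[Si](C)(C)Cl
Why: Silylation is selective for the primary C14 hydroxyl over the hindered secondary C8 hydroxyl.

Step 12
Reactants: 18 C14 tert-butyldimethylsilyl ether
Product: 20 7β-ethynyl alcohol, via β-hydroxy aldehyde 19 (not isolated)
Conditions: i-Bu2AlH (3.2 equiv), CH2Cl2, −78 °C; then MeOH, K2CO3, dimethyl (1-diazo-2-oxopropyl)phosphonate, −78 °C → rt
Reagents that add atoms: dimethyl (1-diazo-2-oxopropyl)phosphonate, CC(=O)C(=[N+]=[N-])P(=O)(OC)OC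
Why: i-Bu2AlH reduces the ester only to the aldehyde stage (aluminium hemiacetal held by the neighbouring alkoxide) and Seyferth–Gilbert homologation with the Ohira–Bestmann reagent then gives the terminal alkyne (C11≡C13), C7 keeping the equatorial β orientation.

Step 13
Reactants: 21 ethyl but-2-ynoate
Product: 23 ethyl (Z)-2-(hydroxymethyl)but-2-enoate, via α-alumino enoate 22 (not isolated)
Conditions: i-Bu2AlH, N-methylmorpholine N-oxide, THF, 0 °C; then CH2O (gas), −78 → 0 °C
Reagents that add atoms: formaldehyde, C=O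
Why: Syn-hydroalumination of the ynoate puts aluminium on the α-carbon and the methyl group cis to the ester, and formaldehyde traps the alkenylalane with retention (vinylalumination), which gives the Z geometry of the side chain.

Step 14
Reactants: 23 ethyl (Z)-2-(hydroxymethyl)but-2-enoate
Product: 24 ethyl (Z)-2-[(tert-butyldimethylsilyloxy)methyl]but-2-enoate
Conditions: t-BuMe2SiCl, imidazole, CH2Cl2, rt
Reagents that add atoms: tert-butyldimethylsilyl chloride, CC(C)(C)[Si](C)(C)Cl
Why: Silylation of the primary allylic alcohol protects it during activation of the acid.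

Step 15
Reactants: 24 ethyl (Z)-2-[(tert-butyldimethylsilyloxy)methyl]but-2-enoate
Product: 25 (Z)-2-[(tert-butyldimethylsilyloxy)methyl]but-2-enoic acid
Conditions: LiOH, THF–H2O, 0 °C → rt; then 1 M HCl to pH 4
Reagents that add atoms: lithium hydroxide, [Li+].[OH-]
Why: Mild saponification at low temperature should give the acid without isomerization of the Z double bond.

Step 16
Reactants: 20 7β-ethynyl alcohol; 25 (Z)-2-[(tert-butyldimethylsilyloxy)methyl]but-2-enoic acid
Product: 27 C8 ester (8α-acyloxy; 6α-boronate; 7β-ethynyl), via mixed anhydride 26 (not isolated)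
Conditions: 25, 2,4,6-Cl3C6H2COCl, Et3N, PhMe, rt; then 20, 70 °C
Reagents that add atoms: none
Why: Yamaguchi esterification through the mixed anhydride acylates the only free hydroxyl (8α, equatorial) with retention at C8, and leaving out a nucleophilic amine catalyst should keep the Z geometry of the acyl group.

Step 17
Reactants: 27 C8 ester
Product: 28 6α-alcohol
Conditions: NaBO3·4H2O, THF–H2O, rt
Reagents that add atoms: sodium perborate NaBO3·4H2O, [Na+].OO[B-](O)(O)O
Why: Perborate oxidation of the C–B bond goes by 1,2-migration of carbon from boron to oxygen with retention, which puts the C6 hydroxyl α, cis to the vinyl group and trans to both ring neighbours.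

Step 18
Reactants: 28 6α-alcohol
Product: 29 trans-fused α-methylene-γ-butyrolactone
Conditions: PdCl2 (5 mol %), SnCl2 (5 mol %), PPh3 (10 mol %), CO (7 atm), MeCN, 75 °C
Reagents that add atoms: carbon monoxide, [C-]#[O+]
Why: Norton-type cyclocarbonylation: the C6 hydroxyl gives an alkoxycarbonylpalladium species that adds syn across the neighbouring alkyne, and protonolysis releases the trans-fused α-methylene lactone, as is known for trans-2-ethynylcyclohexanol.

Step 19
Reactants: 29 trans-fused α-methylene-γ-butyrolactone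
Product: 30 C15 allylic alcohol
Conditions: SeO2 (0.5 equiv), t-BuOOH, CH2Cl2, rt
Reagents that add atoms: selenium dioxide, O=[Se]=O; tert-butyl hydroperoxide, CC(C)(C)OO
Why: SeO2 allylic hydroxylation (ene reaction, then [2,3]-shift) oxidizes the methyl group of the electron-rich isopropenyl unit to C15H2OH, while the vinyl group has no allylic hydrogen and the two electron-poor alkenes should not react.

Step 20
Reactants: 30 C15 allylic alcohol
Product: 31 CNP0338073.1
Conditions: HF·pyridine, THF, 0 °C → rt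
Reagents that add atoms: none
Why: Fluoride cleaves both tert-butyldimethylsilyl ethers under weakly acidic conditions that the α-methylene lactone and the Z ester tolerate.

**Compound list**

1 | methyl 3,5-dimethoxybenzoate | COC(=O)c1cc(OC)cc(OC)c1 | starting material
2 | lithium dienolate of methyl 3,5-dimethoxy-1,4-dihydrobenzoate | [Li+].COC([O-])=C1C=C(OC)CC(OC)=C1 | intermediate
3 | methyl 3,5-dimethoxy-1-[(triisopropylsilyloxy)methyl]cyclohexa-2,5-diene-1-carboxylate | COC(=O)C1(CO[Si](C(C)C)(C(C)C)C(C)C)C=C(OC)CC(OC)=C1 | intermediate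
4 | {3,5-dimethoxy-1-[(triisopropylsilyloxy)methyl]cyclohexa-2,5-dien-1-yl}methanol | OCC1(CO[Si](C(C)C)(C(C)C)C(C)C)C=C(OC)CC(OC)=C1 | intermediate
5 | ethyl (E)-3-(4,4,5,5-tetramethyl-1,3,2-dioxaborolan-2-yl)prop-2-enoate | CCOC(=O)/C=C/B1OC(C)(C)C(C)(C)O1 | starting material
6 | [(E)-3-ethoxy-3-oxoprop-1-en-1-yl]boronic acid | CCOC(=O)/C=C/B(O)O | intermediate
7 | mixed boronic ester of 6 with the CH2OH group of 4 | CCOC(=O)/C=C/B(O)OCC1(CO[Si](C(C)C)(C(C)C)C(C)C)C=C(OC)CC(OC)=C1 | intermediate
8 | conjugated diene boronic ester (2,4-dimethoxycyclohexa-1,3-diene isomer of 7, C10 stereogenic, antipode that leads to 10) | CCOC(=O)/C=C/B(O)OC[C@]1(CO[Si](C(C)C)(C(C)C)C(C)C)CC(OC)=CC(OC)=C1 | intermediate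
9 | cyclic boronic ester cycloadduct (bicyclo[2.2.2]octene fused to a B-hydroxy-1,2-oxaborinane through C6 and the C10 CH2O arm) | OB1OC[C@]2(CO[Si](C(C)C)(C(C)C)C(C)C)C[C@]3(OC)[C@@H](C(=O)OCC)[C@H]1[C@H]2C(OC)=C3 | intermediate
10 | bicyclo[2.2.2]octene alcohol: bridgeheads C5–H and C8–OMe, bridge C4(OMe)=C15H (β), 6α-[(+)-pinanediolatoboryl], 7β-CO2Et, 10α-CH2OH, 10β-CH2OSi(i-Pr)3 | OC[C@]1(CO[Si](C(C)C)(C(C)C)C(C)C)C[C@]2(OC)[C@@H](C(=O)OCC)[C@H](B3O[C@@]4(C)[C@H]5C[C@H](C5(C)C)C[C@H]4O3)[C@H]1C(OC)=C2 | intermediate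
11 | bicyclo[2.2.2]octene aldehyde (10α-CHO analogue of 10) | O=C[C@]1(CO[Si](C(C)C)(C(C)C)C(C)C)C[C@]2(OC)[C@@H](C(=O)OCC)[C@H](B3O[C@@]4(C)[C@H]5C[C@H](C5(C)C)C[C@H]4O3)[C@H]1C(OC)=C2 | intermediate
12 | 10α-vinyl bicyclo[2.2.2]octene | C=C[C@]1(CO[Si](C(C)C)(C(C)C)C(C)C)C[C@]2(OC)[C@@H](C(=O)OCC)[C@H](B3O[C@@]4(C)[C@H]5C[C@H](C5(C)C)C[C@H]4O3)[C@H]1C(OC)=C2 | intermediate
13 | bicyclic β-methoxy ketone (C4 ketone, C8 bridgehead OMe) | C=C[C@]1(CO[Si](C(C)C)(C(C)C)C(C)C)C[C@]2(OC)[C@@H](C(=O)OCC)[C@H](B3O[C@@]4(C)[C@H]5C[C@H](C5(C)C)C[C@H]4O3)[C@H]1C(=O)C2 | intermediate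
14 | cyclohexanone: 5β-acetyl, 6α-[(+)-pinanediolatoboryl], 7β-CO2Et, 8-oxo, 10α-vinyl, 10β-CH2OSi(i-Pr)3 | C=C[C@]1(CO[Si](C(C)C)(C(C)C)C(C)C)CC(=O)[C@@H](C(=O)OCC)[C@H](B3O[C@@]4(C)[C@H]5C[C@H](C5(C)C)C[C@H]4O3)[C@H]1C(C)=O | intermediate
15 | 5β-isopropenyl β-keto ester | C=C[C@]1(CO[Si](C(C)C)(C(C)C)C(C)C)CC(=O)[C@@H](C(=O)OCC)[C@H](B3O[C@@]4(C)[C@H]5C[C@H](C5(C)C)C[C@H]4O3)[C@H]1C(C)=C | intermediate
16 | C14 alcohol (10β-CH2OH β-keto ester) | C=C[C@]1(CO)CC(=O)[C@@H](C(=O)OCC)[C@H](B3O[C@@]4(C)[C@H]5C[C@H](C5(C)C)C[C@H]4O3)[C@H]1C(C)=C | intermediate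
17 | diol (8α-OH, 10β-CH2OH, 7β-CO2Et) | C=C[C@]1(CO)C[C@H](O)[C@@H](C(=O)OCC)[C@H](B3O[C@@]4(C)[C@H]5C[C@H](C5(C)C)C[C@H]4O3)[C@H]1C(C)=C | intermediate
18 | C14 tert-butyldimethylsilyl ether (8α-OH free) | C=C[C@]1(CO[Si](C)(C)C(C)(C)C)C[C@H](O)[C@@H](C(=O)OCC)[C@H](B3O[C@@]4(C)[C@H]5C[C@H](C5(C)C)C[C@H]4O3)[C@H]1C(C)=C | intermediate
19 | β-hydroxy aldehyde (7β-CHO) | C=C[C@]1(CO[Si](C)(C)C(C)(C)C)C[C@H](O)[C@@H](C=O)[C@H](B3O[C@@]4(C)[C@H]5C[C@H](C5(C)C)C[C@H]4O3)[C@H]1C(C)=C | intermediate
20 | 7β-ethynyl alcohol (8α-OH) | C=C[C@]1(CO[Si](C)(C)C(C)(C)C)C[C@H](O)[C@@H](C#C)[C@H](B3O[C@@]4(C)[C@H]5C[C@H](C5(C)C)C[C@H]4O3)[C@H]1C(C)=C | intermediate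
21 | ethyl but-2-ynoate | CC#CC(=O)OCC | starting material
22 | ethyl (E)-2-(diisobutylalumanyl)but-2-enoate | CCOC(=O)/C(=C\C)[Al](CC(C)C)CC(C)C | intermediate
23 | ethyl (Z)-2-(hydroxymethyl)but-2-enoate | CCOC(=O)/C(=C\C)CO | intermediate
24 | ethyl (Z)-2-[(tert-butyldimethylsilyloxy)methyl]but-2-enoate | CCOC(=O)/C(=C\C)CO[Si](C)(C)C(C)(C)C | intermediate
25 | (Z)-2-[(tert-butyldimethylsilyloxy)methyl]but-2-enoic acid | OC(=O)/C(=C\C)CO[Si](C)(C)C(C)(C)C | intermediate
26 | mixed anhydride of 25 with 2,4,6-trichlorobenzoic acid | O=C(OC(=O)/C(=C\C)CO[Si](C)(C)C(C)(C)C)c1c(Cl)cc(Cl)cc1Cl | intermediate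
27 | C8 ester (8α-acyloxy, 6α-boronate, 7β-ethynyl) | C=C[C@]1(CO[Si](C)(C)C(C)(C)C)C[C@H](OC(=O)/C(=C\C)CO[Si](C)(C)C(C)(C)C)[C@@H](C#C)[C@H](B3O[C@@]4(C)[C@H]5C[C@H](C5(C)C)C[C@H]4O3)[C@H]1C(C)=C | intermediate
28 | 6α-alcohol | C=C[C@]1(CO[Si](C)(C)C(C)(C)C)C[C@H](OC(=O)/C(=C\C)CO[Si](C)(C)C(C)(C)C)[C@@H](C#C)[C@H](O)[C@H]1C(C)=C | intermediate
29 | trans-fused α-methylene-γ-butyrolactone (5β-isopropenyl, both silyl ethers on) | C=C[C@]1(CO[Si](C)(C)C(C)(C)C)C[C@H](OC(=O)/C(=C\C)CO[Si](C)(C)C(C)(C)C)[C@H]2C(=C)C(=O)O[C@@H]2[C@H]1C(C)=C | intermediate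
30 | C15 allylic alcohol (bis-silyl ether of the target) | C=C[C@]1(CO[Si](C)(C)C(C)(C)C)C[C@H](OC(=O)/C(=C\C)CO[Si](C)(C)C(C)(C)C)[C@H]2C(=C)C(=O)O[C@@H]2[C@H]1C(=C)CO | intermediate
31 | CNP0338073.1 | C=C[C@]1(CO)C[C@H](OC(=O)/C(=C\C)CO)[C@H]2C(=C)C(=O)O[C@@H]2[C@H]1C(=C)CO | target

**Step count and risks**

Total steps: 20. Longest linear sequence: 16 (steps 1, 2, 4–12, 16–20).

Step 4. The cascade makes both antipodal cores by design, so the route depends on the two (+)-pinanediol boronates being separable; they may co-elute. Fallback, from 4 and 6 back to 10: run the tethered cycloaddition as before but release boron with pinacol, which gives the racemic pinacol boronate alcohol F1. Esterify its primary hydroxyl with (S)-O-acetylmandelic acid (dicyclohexylcarbodiimide, 4-dimethylaminopyridine) and separate the two diastereomeric esters by crystallization or chromatography. The ester with the required core, the O-acetylmandelate F2, is then treated with K2CO3 in EtOH to remove the acyl group, and with (+)-pinanediol in PhMe to displace pinacol from boron, which returns 10.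

Step 10. Hydride may not be delivered by the C14 hydroxyl (external attack on the less hindered α face, or stalling at a C14–O–C8 hemiketal), which would give the axial 8β alcohol. Fallback, from 16 back to 27: use that outcome deliberately. Silylate the C14 hydroxyl first (t-BuMe2SiCl, imidazole) to give the silyl ether keto ester F3. NaBH4 in MeOH at −40 °C should then attack anti to the axial CH2OSi group and give the 8β-alcohol F4. i-Bu2AlH followed by the Ohira–Bestmann reagent gives the 8β-hydroxy alkyne F5. Mitsunobu esterification with acid 25 (PPh3, diisopropyl azodicarboxylate) inverts C8 and gives 27 directly.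

Step 18. The one-pot alkoxycarbonylation may stall or be diverted by the other alkenes of the substrate. Fallback, from 28 back to 29: hydrostannation of the terminal alkyne (n-Bu3SnH, PdCl2(PPh3)2 cat., THF), steered to the internal position by the neighbouring hydroxyl, gives the alkenylstannane F6. I2 in CH2Cl2 converts it into the 2-iodoalkene F7. Carbonylative lactonization of this vinyl iodide (Pd(PPh3)4 cat., CO at 1 atm, Et3N, MeCN, 60 °C) closes the same α-methylene lactone 29.

**Further compounds**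

F1 | step 4 | racemic pinacol boronate alcohol (pinacol analogue of 10; required enantiomer drawn) | OC[C@]1(CO[Si](C(C)C)(C(C)C)C(C)C)C[C@]2(OC)[C@@H](C(=O)OCC)[C@H](B3OC(C)(C)C(C)(C)O3)[C@H]1C(OC)=C2
F2 | step 4 | (S)-O-acetylmandelate of the required enantiomer of F1 | CC(=O)O[C@H](C(=O)OC[C@]1(CO[Si](C(C)C)(C(C)C)C(C)C)C[C@]2(OC)[C@@H](C(=O)OCC)[C@H](B3OC(C)(C)C(C)(C)O3)[C@H]1C(OC)=C2)c1ccccc1
F3 | step 10 | C14 tert-butyldimethylsilyl ether of keto ester 16 | C=C[C@]1(CO[Si](C)(C)C(C)(C)C)CC(=O)[C@@H](C(=O)OCC)[C@H](B3O[C@@]4(C)[C@H]5C[C@H](C5(C)C)C[C@H]4O3)[C@H]1C(C)=C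
F4 | step 10 | 8β-alcohol (C8 epimer of 18) | C=C[C@]1(CO[Si](C)(C)C(C)(C)C)C[C@@H](O)[C@@H](C(=O)OCC)[C@H](B3O[C@@]4(C)[C@H]5C[C@H](C5(C)C)C[C@H]4O3)[C@H]1C(C)=C
F5 | step 10 | 8β-hydroxy alkyne (C8 epimer of 20) | C=C[C@]1(CO[Si](C)(C)C(C)(C)C)C[C@@H](O)[C@@H](C#C)[C@H](B3O[C@@]4(C)[C@H]5C[C@H](C5(C)C)C[C@H]4O3)[C@H]1C(C)=C
F6 | step 18 | 7β-[1-(tributylstannyl)ethenyl] 6α-alcohol | C=C[C@]1(CO[Si](C)(C)C(C)(C)C)C[C@H](OC(=O)/C(=C\C)CO[Si](C)(C)C(C)(C)C)[C@@H](C(=C)[Sn](CCCC)(CCCC)CCCC)[C@H](O)[C@H]1C(C)=C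
F7 | step 18 | 7β-(1-iodoethenyl) 6α-alcohol | C=C[C@]1(CO[Si](C)(C)C(C)(C)C)C[C@H](OC(=O)/C(=C\C)CO[Si](C)(C)C(C)(C)C)[C@@H](C(I)=C)[C@H](O)[C@H]1C(C)=C
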